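**Retrosynthetic overview**
1. Target ⇐ C7 carbamoylation and desilylation of a macrolactam; the arene is bought and the only ring made is the 19-membered lactam, closed late at N–C20 by intramolecular copper-catalysed amidation of an aryl bromide (step 20).
2. Seco-amide ⇐ C3–C4 B-alkyl Suzuki coupling of a C4 borane with (Z)-3-iodo-2-methylprop-2-enamide (C1–C3, from propargyl alcohol).
3. C4–C7 with C6/C7 ⇐ (Z)-γ-methoxyallylboration of a (Z)-enal, itself from Still–Gennari olefination of the C9 aldehyde (sets 8Z).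
4. C9–C11 with C10/C11 ⇐ (Z)-crotylboration of an α-methoxy aldehyde; C12 ⇐ proposed new enantioselective anodic enamine α-methoxylation.
5. C11 aldehyde ⇐ Evans benzylation (C14) with a 3-bromo-5-silyloxybenzyl bromide, then two-carbon homologation.

Assumption and numbering: the SMILES is taken literally, so both trisubstituted alkenes are Z (C1 cis to C4; C7 cis to C10) with 6S,7S,10S,11R,12S,14R; ansamycin numbering is used (C1 lactam carbonyl to C15 benzylic CH2, arene C16–C21 with O on C18 and N on C20).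

Step 1
Reactants: 1 3-bromo-5-methylphenol
Product: 2 (3-bromo-5-methylphenoxy)triisopropylsilane
Conditions: i-Pr3SiCl, imidazole, DMF, 23 °C
Reagents that add atoms: triisopropylsilyl chloride, CC(C)[Si](Cl)(C(C)C)C(C)C
Why: Imidazole-promoted O-silylation of a phenol gives a TIPS aryl ether that tolerates the later bases, hydrides and oxidants; no stereocentre is involved.

Step 2
Reactants: 2 (3-bromo-5-methylphenoxy)triisopropylsilane
Product: 3 [3-bromo-5-(bromomethyl)phenoxy]triisopropylsilane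
Conditions: N-bromosuccinimide (1.0 equiv), AIBN (cat.), PhCF3, 85 °C
Reagents that add atoms: N-bromosuccinimide, O=C1CCC(=O)N1Br
Why: Wohl–Ziegler radical bromination attacks the only benzylic C–H bonds, while the bromo-substituted silylated ring resists electrophilic bromination under radical conditions.

Step 3
Reactants: 4 (S)-4-benzyl-3-propanoyl-1,3-oxazolidin-2-one; 3 [3-bromo-5-(bromomethyl)phenoxy]triisopropylsilane
Product: 6 (S)-4-benzyl-3-[(R)-3-[3-bromo-5-(triisopropylsilyloxy)phenyl]-2-methylpropanoyl]-1,3-oxazolidin-2-one, via sodium Z-enolate 5 (not isolated)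
Conditions: NaN(SiMe3)2, THF, −78 °C; then 3, −78 → −40 °C
Reagents that add atoms: none
Why: Evans asymmetric alkylation, in which the chelated Z-enolate is benzylated on the face opposite the auxiliary benzyl group, sets C14 as R.

Step 4
Reactants: 6 alkylated imide
Product: 7 (R)-3-[3-bromo-5-(triisopropylsilyloxy)phenyl]-2-methylpropan-1-ol
Conditions: LiBH4, MeOH (1 equiv), Et2O, 0 °C
Reagents that add atoms: none
Why: Reductive cleavage of the Evans imide gives the primary alcohol without touching C14, the aryl bromide or the silyl ether.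

Step 5
Reactants: 7 primary alcohol
Product: 8 [3-bromo-5-[(R)-3-iodo-2-methylpropyl]phenoxy]triisopropylsilane
Conditions: I2, PPh3, imidazole, CH2Cl2, 0 → 23 °C
Reagents that add atoms: iodine, II
Why: Appel-type iodination proceeds by SN2 displacement at the primary carbon C13, so the adjacent stereocentre is unaffected.

Step 6
Reactants: 8 primary iodide
Product: 10 (S)-5-[3-bromo-5-(triisopropylsilyloxy)phenyl]-4-methylpentanal, via N,N-dimethylhydrazone 9 (not isolated)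
Conditions: acetaldehyde N,N-dimethylhydrazone, LiN(i-Pr)2, THF, 0 °C; 8, −78 → 23 °C; then aq. oxalic acid, Et2O, 23 °C
Reagents that add atoms: acetaldehyde N,N-dimethylhydrazone, C/C=N/N(C)C; water, O
Why: Corey–Enders alkylation of the lithiated hydrazone (an acetaldehyde enolate equivalent) with the primary iodide, then mild acid hydrolysis, adds C12 and C11 as the aldehyde; the descriptor at C14 changes to S only through CIP priorities.

Step 7
Reactants: 10 (S)-5-[3-bromo-5-(triisopropylsilyloxy)phenyl]-4-methylpentanal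
Product: 11 (2S,4R)-5-[3-bromo-5-(triisopropylsilyloxy)phenyl]-2-methoxy-4-methylpentanal
Conditions: (2S,5S)-5-benzyl-2-tert-butyl-3-methylimidazolidin-4-one·CF3CO2H (20 mol%), MeOH (10 equiv), 2,6-lutidine, n-Bu4NBF4, MeCN, undivided cell, graphite anode, Pt cathode, constant current (2.2 F/mol), −20 °C; used crude
Reagents that add atoms: methanol, CO
Why: Proposed new method: the imidazolidinone condenses with 10 to the E-enamine, anodic one-electron oxidation (well below the arene potential) gives the 3π-electron radical cation, methanol adds to the Si face of C12 (the face away from the catalyst benzyl group), a second anodic oxidation gives the iminium ion and hydrolysis releases the aldehyde with C12 set as S under catalyst control, while protons are reduced to H2 at the cathode; the closest known reaction types are SOMO-activation α-functionalisation of aldehydes via enamine radical cations, anodic α-oxyamination under enamine catalysis and the racemic anodic α-methoxylation of preformed enamines.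

Step 8
Reactants: 11 α-methoxy aldehyde
Product: 13 (3S,4R,5S,7R)-8-[3-bromo-5-(triisopropylsilyloxy)phenyl]-5-methoxy-3,7-dimethyloct-1-en-4-ol, via O-boryl ether 12 (not isolated)
Conditions: cis-2-butene, KOt-Bu, n-BuLi, THF, −78 → −45 °C; (+)-Ipc2BOMe (from (−)-α-pinene), −78 °C; BF3·OEt2; 11, −78 °C; then ethanolamine, 23 °C
Reagents that add atoms: cis-2-butene, C/C=C\C
Why: Brown asymmetric crotylboration through a chair transition state, where the Z-crotyl geometry gives the 10,11-syn relationship and the (+)-Ipc2B reagent attacks the Re face of C11, which is also the Felkin/Cornforth-preferred face (matched), sets C10 as S and C11 as R.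

Step 9
Reactants: 13 homoallylic alcohol
Product: 14 tert-butyl{[(3S,4R,5S,7R)-8-[3-bromo-5-(triisopropylsilyloxy)phenyl]-5-methoxy-3,7-dimethyloct-1-en-4-yl]oxy}dimethylsilane
Conditions: t-BuMe2SiOTf, 2,6-lutidine, CH2Cl2, −78 → 0 °C
Reagents that add atoms: tert-butyldimethylsilyl triflate, CC(C)(C)[Si](C)(C)OS(=O)(=O)C(F)(F)F
Why: Silyl triflate silylation protects the hindered C11 hydroxyl through the oxidation, olefination and organometallic steps that follow.

Step 10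
Reactants: 14 TBS ether
Product: 16 (2R,3R,4S,6R)-7-[3-bromo-5-(triisopropylsilyloxy)phenyl]-3-(tert-butyldimethylsilyloxy)-4-methoxy-2,6-dimethylheptanal, via ozonide 15 (not isolated)
Conditions: O3, CH2Cl2, pyridine, −78 °C (indicator end point); then PPh3, −78 → 23 °C
Reagents that add atoms: ozone, [O-][O+]=O
Why: Ozonolysis with reductive work-up cleaves the only monosubstituted alkene to the C9 aldehyde under neutral cold conditions that preserve the α-stereocentre C10.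

Step 11
Reactants: 16 C9 aldehyde
Product: 17 ethyl (2Z,4S,5R,6S,8R)-9-[3-bromo-5-(triisopropylsilyloxy)phenyl]-5-(tert-butyldimethylsilyloxy)-6-methoxy-2,4,8-trimethylnon-2-enoate
Conditions: ethyl 2-[bis(2,2,2-trifluoroethoxy)phosphoryl]propanoate, KN(SiMe3)2, 18-crown-6, THF, −78 °C
Reagents that add atoms: ethyl 2-[bis(2,2,2-trifluoroethoxy)phosphoryl]propanoate, CCOC(=O)C(C)P(=O)(OCC(F)(F)F)OCC(F)(F)F
Why: Still–Gennari modification of the Horner–Wadsworth–Emmons reaction, whose electron-poor phosphonate eliminates under kinetic control, gives the Z-trisubstituted enoate (C7 cis to C10).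

Step 12
Reactants: 17 Z-enoate
Product: 18 (2Z,4S,5R,6S,8R)-9-[3-bromo-5-(triisopropylsilyloxy)phenyl]-5-(tert-butyldimethylsilyloxy)-6-methoxy-2,4,8-trimethylnon-2-en-1-ol
Conditions: i-Bu2AlH, CH2Cl2, −78 °C; aq. Rochelle salt
Reagents that add atoms: none
Why: 1,2-Reduction of the enoate gives the allylic alcohol without change of alkene geometry.

Step 13
Reactants: 18 Z-allylic alcohol
Product: 19 (2Z,4S,5R,6S,8R)-9-[3-bromo-5-(triisopropylsilyloxy)phenyl]-5-(tert-butyldimethylsilyloxy)-6-methoxy-2,4,8-trimethylnon-2-enal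
Conditions: Dess–Martin periodinane, NaHCO3, CH2Cl2, 0 °C; used at once
Reagents that add atoms: none
Why: Buffered Dess–Martin oxidation is non-acidic and keeps the Z geometry of the sensitive enal.

Step 14
Reactants: 19 Z-enal
Product: 21 (3S,4S,5Z,7S,8R,9S,11R)-12-[3-bromo-5-(triisopropylsilyloxy)phenyl]-8-(tert-butyldimethylsilyloxy)-3,9-dimethoxy-5,7,11-trimethyldodeca-1,5-dien-4-ol, via O-boryl ether 20 (not isolated)
Conditions: allyl methyl ether, s-BuLi, THF, −78 °C; (+)-Ipc2BOMe; BF3·OEt2; 19, −78 °C; then ethanolamine, 23 °C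
Reagents that add atoms: allyl methyl ether, COCC=C
Why: Brown (Z)-γ-methoxyallylboration via a chair transition state, where the Z enol ether geometry gives the syn 6-methoxy-7-hydroxy pair and the (+)-Ipc2B reagent adds to the Re face of C7, sets C6 and C7 both as S under reagent control.

Step 15
Reactants: 21 dienol
Product: 22 triethyl{[(3S,4S,5Z,7S,8R,9S,11R)-12-[3-bromo-5-(triisopropylsilyloxy)phenyl]-8-(tert-butyldimethylsilyloxy)-3,9-dimethoxy-5,7,11-trimethyldodeca-1,5-dien-4-yl]oxy}silane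
Conditions: Et3SiCl, imidazole, DMAP (cat.), DMF, 0 → 23 °C
Reagents that add atoms: chlorotriethylsilane, CC[Si](Cl)(CC)CC
Why: The C7 hydroxyl is masked as the more labile TES ether so that it cannot add to the enamide during ring closure and can later be removed in the presence of the TBS and TIPS ethers.

Step 16
Reactants: 23 prop-2-yn-1-ol
Product: 25 (Z)-3-iodo-2-methylprop-2-en-1-ol, via alkenylmagnesium alkoxide 24 (not isolated)
Conditions: MeMgBr (2.5 equiv), CuI (10 mol%), Et2O/THF, −10 → 23 °C; then I2, −10 °C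
Reagents that add atoms: methylmagnesium bromide, C[Mg]Br; iodine, II
Why: Copper-catalysed anti-carbomagnesiation of the propargylic alkoxide gives a chelated alkenylmagnesium with Mg cis to the CH2O group, and iodinolysis with retention gives the Z-vinyl iodide.

Step 17
Reactants: 25 (Z)-3-iodo-2-methylprop-2-en-1-ol
Product: 27 (Z)-3-iodo-2-methylprop-2-enoic acid, via enal 26 (not isolated)
Conditions: MnO2, CH2Cl2, 23 °C, dark; filter; then NaClO2, NaH2PO4, 2-methyl-2-butene, t-BuOH/H2O, 0 °C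
Reagents that add atoms: sodium chlorite, [Na+].[O-]Cl=O
Why: Allylic oxidation followed by Pinnick oxidation gives the acid under neutral to weakly acidic conditions that retain the Z geometry.

Step 18
Reactants: 27 (Z)-3-iodo-2-methylprop-2-enoic acid
Product: 29 (Z)-3-iodo-2-methylprop-2-enamide, via acid chloride 28 (not isolated)
Conditions: (COCl)2, DMF (cat.), CH2Cl2, 0 °C; then NH3 (0.5 M in dioxane), −20 °C
Reagents that add atoms: ammonia, N
Why: Acylation of ammonia by the acid chloride at low temperature is much faster than addition–elimination at the β-iodo carbon, so the Z-iodoacrylamide is obtained.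

Step 19
Reactants: 22 TES-protected diene; 29 (Z)-3-iodo-2-methylprop-2-enamide
Product: 31 (2Z,6S,7S,8Z,10S,11R,12S,14R)-15-[3-bromo-5-(triisopropylsilyloxy)phenyl]-11-(tert-butyldimethylsilyloxy)-6,12-dimethoxy-2,8,10,14-tetramethyl-7-(triethylsilyloxy)pentadeca-2,8-dienamide, via B-alkyl-9-BBN 30 (not isolated)
Conditions: 9-BBN dimer, THF, 23 °C; then 29 (1.5 equiv), Pd(dppf)Cl2 (5 mol%), AsPh3, aq. K3PO4, DMF, 23 °C
Reagents that add atoms: none
Why: 9-BBN hydroborates only the monosubstituted alkene, and the B-alkyl Suzuki–Miyaura coupling retains the vinyl iodide geometry (zerovalent palladium inserts into the vinyl iodide far faster than into the aryl bromide at room temperature), forming C3–C4 with the 2Z alkene.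

Step 20
Reactants: 31 seco-amide
Product: 32 7-O-descarbamoyl-7-O-triethylsilyl-11-O-(tert-butyldimethylsilyl)-18-O-triisopropylsilyl derivative of 36 (19-membered lactam; N–C20 bond closed)
Conditions: CuI (0.5 equiv), N,N′-dimethylethylenediamine, K2CO3, toluene (2 mM), 100 °C
Reagents that add atoms: none
Why: Intramolecular Goldberg-type amidation of the aryl bromide by the primary amide under high dilution closes the macrolactam, a ring closure with precedent on closely related ansamycin seco-amides; no stereocentre is touched.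

Step 21
Reactants: 32 tris-silylated macrolactam
Product: 33 7-O-descarbamoyl-11-O-(tert-butyldimethylsilyl)-18-O-triisopropylsilyl derivative of 36 (free C7 hydroxyl)
Conditions: PPTS, MeOH/CH2Cl2, 0 °C
Reagents that add atoms: none
Why: Acid-catalysed methanolysis removes the secondary TES ether much faster than the hindered TBS ether or the aryl TIPS ether.

Step 22
Reactants: 33 C7 alcohol
Product: 35 11-O-(tert-butyldimethylsilyl)-18-O-triisopropylsilyl ether of 36, via trichloroacetylcarbamate 34 (not isolated)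
Conditions: Cl3CC(O)NCO, CH2Cl2, 0 °C; then neutral Al2O3, 23 °C
Reagents that add atoms: trichloroacetyl isocyanate, O=C=NC(=O)C(Cl)(Cl)Cl
Why: The isocyanate acylates the only free hydroxyl (the anilide N–H is inert) and hydrolysis of the trichloroacetyl group on alumina gives the primary carbamate with retention at C7.

Step 23
Reactants: 35 bis-silyl ether
Product: 36 (4Z,8S,9S,10Z,12S,13R,14S,16R)-13,20-dihydroxy-8,14-dimethoxy-4,10,12,16-tetramethyl-3-oxo-2-azabicyclo[16.3.1]docosa-1(22),4,10,18,20-pentaen-9-yl carbamate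
Conditions: HF·pyridine, pyridine, THF, 0 → 23 °C
Reagents that add atoms: none
Why: Fluoride-mediated global desilylation cleaves the C11 TBS ether and the aryl TIPS ether while the carbamate, the lactam and both Z alkenes are stable.

**Compound list**
1 | 3-bromo-5-methylphenol | Cc1cc(O)cc(Br)c1 | starting material
2 | (3-bromo-5-methylphenoxy)triisopropylsilane | Cc1cc(Br)cc(O[Si](C(C)C)(C(C)C)C(C)C)c1 | intermediate
3 | [3-bromo-5-(bromomethyl)phenoxy]triisopropylsilane | BrCc1cc(Br)cc(O[Si](C(C)C)(C(C)C)C(C)C)c1 | intermediate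
4 | (S)-4-benzyl-3-propanoyl-1,3-oxazolidin-2-one | CCC(=O)N1C(=O)OC[C@@H]1Cc1ccccc1 | starting material
5 | sodium (Z)-enolate of 4 | [Na+].C/C=C(\[O-])N1C(=O)OC[C@@H]1Cc1ccccc1 | intermediate (not isolated)
6 | (S)-4-benzyl-3-[(R)-3-[3-bromo-5-(triisopropylsilyloxy)phenyl]-2-methylpropanoyl]-1,3-oxazolidin-2-one | O=C1OC[C@H](Cc2ccccc2)N1C(=O)[C@H](C)Cc1cc(Br)cc(O[Si](C(C)C)(C(C)C)C(C)C)c1 | intermediate
7 | (R)-3-[3-bromo-5-(triisopropylsilyloxy)phenyl]-2-methylpropan-1-ol | OC[C@H](C)Cc1cc(Br)cc(O[Si](C(C)C)(C(C)C)C(C)C)c1 | intermediate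
8 | [3-bromo-5-[(R)-3-iodo-2-methylpropyl]phenoxy]triisopropylsilane | IC[C@H](C)Cc1cc(Br)cc(O[Si](C(C)C)(C(C)C)C(C)C)c1 | intermediate
9 | (E)-N,N-dimethylhydrazone of 10 | CN(C)/N=C/CC[C@H](C)Cc1cc(Br)cc(O[Si](C(C)C)(C(C)C)C(C)C)c1 | intermediate (not isolated)
10 | (S)-5-[3-bromo-5-(triisopropylsilyloxy)phenyl]-4-methylpentanal | O=CCC[C@H](C)Cc1cc(Br)cc(O[Si](C(C)C)(C(C)C)C(C)C)c1 | intermediate
11 | (2S,4R)-5-[3-bromo-5-(triisopropylsilyloxy)phenyl]-2-methoxy-4-methylpentanal | CO[C@H](C=O)C[C@H](C)Cc1cc(Br)cc(O[Si](C(C)C)(C(C)C)C(C)C)c1 | intermediate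
12 | O-[bis(isopinocampheyl)boryl] ether of 13 | C=C[C@H](C)[C@@H](OB([C@H]1C[C@H]2C[C@@H]([C@@H]1C)C2(C)C)[C@H]1C[C@H]2C[C@@H]([C@@H]1C)C2(C)C)[C@@H](OC)C[C@H](C)Cc1cc(Br)cc(O[Si](C(C)C)(C(C)C)C(C)C)c1 | intermediate (not isolated)
13 | (3S,4R,5S,7R)-8-[3-bromo-5-(triisopropylsilyloxy)phenyl]-5-methoxy-3,7-dimethyloct-1-en-4-ol | C=C[C@H](C)[C@@H](O)[C@@H](OC)C[C@H](C)Cc1cc(Br)cc(O[Si](C(C)C)(C(C)C)C(C)C)c1 | intermediate
14 | tert-butyl{[(3S,4R,5S,7R)-8-[3-bromo-5-(triisopropylsilyloxy)phenyl]-5-methoxy-3,7-dimethyloct-1-en-4-yl]oxy}dimethylsilane | C=C[C@H](C)[C@@H](O[Si](C)(C)C(C)(C)C)[C@@H](OC)C[C@H](C)Cc1cc(Br)cc(O[Si](C(C)C)(C(C)C)C(C)C)c1 | intermediate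
15 | ozonide (1,2,4-trioxolane, epimers at the ring carbon) of 14 | C1(OCOO1)[C@H](C)[C@@H](O[Si](C)(C)C(C)(C)C)[C@@H](OC)C[C@H](C)Cc1cc(Br)cc(O[Si](C(C)C)(C(C)C)C(C)C)c1 | intermediate (not isolated)
16 | (2R,3R,4S,6R)-7-[3-bromo-5-(triisopropylsilyloxy)phenyl]-3-(tert-butyldimethylsilyloxy)-4-methoxy-2,6-dimethylheptanal | O=C[C@H](C)[C@@H](O[Si](C)(C)C(C)(C)C)[C@@H](OC)C[C@H](C)Cc1cc(Br)cc(O[Si](C(C)C)(C(C)C)C(C)C)c1 | intermediate
17 | ethyl (2Z,4S,5R,6S,8R)-9-[3-bromo-5-(triisopropylsilyloxy)phenyl]-5-(tert-butyldimethylsilyloxy)-6-methoxy-2,4,8-trimethylnon-2-enoate | CCOC(=O)/C(C)=C\[C@H](C)[C@@H](O[Si](C)(C)C(C)(C)C)[C@@H](OC)C[C@H](C)Cc1cc(Br)cc(O[Si](C(C)C)(C(C)C)C(C)C)c1 | intermediate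
18 | (2Z,4S,5R,6S,8R)-9-[3-bromo-5-(triisopropylsilyloxy)phenyl]-5-(tert-butyldimethylsilyloxy)-6-methoxy-2,4,8-trimethylnon-2-en-1-ol | OC/C(C)=C\[C@H](C)[C@@H](O[Si](C)(C)C(C)(C)C)[C@@H](OC)C[C@H](C)Cc1cc(Br)cc(O[Si](C(C)C)(C(C)C)C(C)C)c1 | intermediate
19 | (2Z,4S,5R,6S,8R)-9-[3-bromo-5-(triisopropylsilyloxy)phenyl]-5-(tert-butyldimethylsilyloxy)-6-methoxy-2,4,8-trimethylnon-2-enal | O=C/C(C)=C\[C@H](C)[C@@H](O[Si](C)(C)C(C)(C)C)[C@@H](OC)C[C@H](C)Cc1cc(Br)cc(O[Si](C(C)C)(C(C)C)C(C)C)c1 | intermediate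
20 | O-[bis(isopinocampheyl)boryl] ether of 21 | C=C[C@H](OC)[C@@H](OB([C@H]1C[C@H]2C[C@@H]([C@@H]1C)C2(C)C)[C@H]1C[C@H]2C[C@@H]([C@@H]1C)C2(C)C)/C(C)=C\[C@H](C)[C@@H](O[Si](C)(C)C(C)(C)C)[C@@H](OC)C[C@H](C)Cc1cc(Br)cc(O[Si](C(C)C)(C(C)C)C(C)C)c1 | intermediate (not isolated)
21 | (3S,4S,5Z,7S,8R,9S,11R)-12-[3-bromo-5-(triisopropylsilyloxy)phenyl]-8-(tert-butyldimethylsilyloxy)-3,9-dimethoxy-5,7,11-trimethyldodeca-1,5-dien-4-ol | C=C[C@H](OC)[C@@H](O)/C(C)=C\[C@H](C)[C@@H](O[Si](C)(C)C(C)(C)C)[C@@H](OC)C[C@H](C)Cc1cc(Br)cc(O[Si](C(C)C)(C(C)C)C(C)C)c1 | intermediate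
22 | triethyl{[(3S,4S,5Z,7S,8R,9S,11R)-12-[3-bromo-5-(triisopropylsilyloxy)phenyl]-8-(tert-butyldimethylsilyloxy)-3,9-dimethoxy-5,7,11-trimethyldodeca-1,5-dien-4-yl]oxy}silane | C=C[C@H](OC)[C@@H](O[Si](CC)(CC)CC)/C(C)=C\[C@H](C)[C@@H](O[Si](C)(C)C(C)(C)C)[C@@H](OC)C[C@H](C)Cc1cc(Br)cc(O[Si](C(C)C)(C(C)C)C(C)C)c1 | intermediate
23 | prop-2-yn-1-ol | C#CCO | starting material
24 | bromomagnesium (Z)-3-(bromomagnesio)-2-methylprop-2-en-1-olate | Br[Mg]OC/C(C)=C\[Mg]Br | intermediate (not isolated)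
25 | (Z)-3-iodo-2-methylprop-2-en-1-ol | OC/C(C)=C\I | intermediate
26 | (Z)-3-iodo-2-methylprop-2-enal | O=C/C(C)=C\I | intermediate (not isolated)
27 | (Z)-3-iodo-2-methylprop-2-enoic acid | OC(=O)/C(C)=C\I | intermediate
28 | (Z)-3-iodo-2-methylprop-2-enoyl chloride | ClC(=O)/C(C)=C\I | intermediate (not isolated)
29 | (Z)-3-iodo-2-methylprop-2-enamide | NC(=O)/C(C)=C\I | intermediate
30 | B-alkyl-9-borabicyclo[3.3.1]nonane from 22 (boron on C4) | B1(C2CCCC1CCC2)CC[C@H](OC)[C@@H](O[Si](CC)(CC)CC)/C(C)=C\[C@H](C)[C@@H](O[Si](C)(C)C(C)(C)C)[C@@H](OC)C[C@H](C)Cc1cc(Br)cc(O[Si](C(C)C)(C(C)C)C(C)C)c1 | intermediate (not isolated)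
31 | (2Z,6S,7S,8Z,10S,11R,12S,14R)-15-[3-bromo-5-(triisopropylsilyloxy)phenyl]-11-(tert-butyldimethylsilyloxy)-6,12-dimethoxy-2,8,10,14-tetramethyl-7-(triethylsilyloxy)pentadeca-2,8-dienamide | NC(=O)/C(C)=C\CC[C@H](OC)[C@@H](O[Si](CC)(CC)CC)/C(C)=C\[C@H](C)[C@@H](O[Si](C)(C)C(C)(C)C)[C@@H](OC)C[C@H](C)Cc1cc(Br)cc(O[Si](C(C)C)(C(C)C)C(C)C)c1 | intermediate
32 | 7-O-descarbamoyl-7-O-triethylsilyl-11-O-(tert-butyldimethylsilyl)-18-O-triisopropylsilyl derivative of 36 | CO[C@H]1C[C@H](C)Cc2cc(O[Si](C(C)C)(C(C)C)C(C)C)cc(c2)NC(=O)/C(C)=C\CC[C@H](OC)[C@@H](O[Si](CC)(CC)CC)/C(C)=C\[C@H](C)[C@H]1O[Si](C)(C)C(C)(C)C | intermediate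
33 | 7-O-descarbamoyl-11-O-(tert-butyldimethylsilyl)-18-O-triisopropylsilyl derivative of 36 | CO[C@H]1C[C@H](C)Cc2cc(O[Si](C(C)C)(C(C)C)C(C)C)cc(c2)NC(=O)/C(C)=C\CC[C@H](OC)[C@@H](O)/C(C)=C\[C@H](C)[C@H]1O[Si](C)(C)C(C)(C)C | intermediate
34 | 7-O-(N-trichloroacetylcarbamoyl) derivative of 33 | CO[C@H]1C[C@H](C)Cc2cc(O[Si](C(C)C)(C(C)C)C(C)C)cc(c2)NC(=O)/C(C)=C\CC[C@H](OC)[C@@H](OC(=O)NC(=O)C(Cl)(Cl)Cl)/C(C)=C\[C@H](C)[C@H]1O[Si](C)(C)C(C)(C)C | intermediate (not isolated)
35 | 11-O-(tert-butyldimethylsilyl)-18-O-triisopropylsilyl ether of 36 | CO[C@H]1C[C@H](C)Cc2cc(O[Si](C(C)C)(C(C)C)C(C)C)cc(c2)NC(=O)/C(C)=C\CC[C@H](OC)[C@@H](OC(N)=O)/C(C)=C\[C@H](C)[C@H]1O[Si](C)(C)C(C)(C)C | intermediate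
36 | (4Z,8S,9S,10Z,12S,13R,14S,16R)-13,20-dihydroxy-8,14-dimethoxy-4,10,12,16-tetramethyl-3-oxo-2-azabicyclo[16.3.1]docosa-1(22),4,10,18,20-pentaen-9-yl carbamate (CNP0138687.2) | CO[C@H]1C[C@H](C)Cc2cc(O)cc(c2)NC(=O)/C(C)=C\CC[C@H](OC)[C@@H](OC(N)=O)/C(C)=C\[C@H](C)[C@H]1O | target

**Totals**
Total step count: 23. Longest linear sequence: 20 steps (1 → 36 through steps 1–15 and 19–23); the three-step branch 23 → 29 (steps 16–18) joins at step 19.

**Steps most likely to fail, with fallbacks**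

Step 7 (the proposed new α-methoxylation). Risks are acetal formation, over-oxidation and erosion of the C12 configuration. The fallback uses known chemistry, sets out from 10 and comes back at 11. D-Proline-catalysed α-aminoxylation of 10 with nitrosobenzene, with NaBH4 reduction in the same flask, gives (2S,4R)-5-[3-bromo-5-(triisopropylsilyloxy)phenyl]-4-methyl-2-(phenylaminooxy)pentan-1-ol F1. Zn/AcOH cleaves the N–O bond to give (2S,4R)-5-[3-bromo-5-(triisopropylsilyloxy)phenyl]-4-methylpentane-1,2-diol F2. Selective silylation of the primary hydroxyl (t-BuMe2SiCl, imidazole) gives (2S,4R)-5-[3-bromo-5-(triisopropylsilyloxy)phenyl]-1-(tert-butyldimethylsilyloxy)-4-methylpentan-2-ol F3. O-Methylation (MeOTf, 2,6-di-tert-butyl-4-methylpyridine) gives tert-butyl{[(2S,4R)-5-[3-bromo-5-(triisopropylsilyloxy)phenyl]-2-methoxy-4-methylpentyl]oxy}dimethylsilane F4. Camphorsulfonic acid in MeOH at 0 °C removes the primary alkyl silyl ether but not the aryl TIPS ether and gives (2S,4R)-5-[3-bromo-5-(triisopropylsilyloxy)phenyl]-2-methoxy-4-methylpentan-1-ol F5, and Parikh–Doering oxidation returns 11.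

Step 19 (B-alkyl Suzuki coupling). Risks are competing insertion into the aryl bromide, loss of the aryl silyl ether under aqueous base, and instability of the β-iodoacrylamide. The fallback sets out from 22 and comes back at 31 by a hydroformylation/olefination approach. Linear-selective hydroformylation of the terminal alkene of 22 (Rh(acac)(CO)2, BIPHEPHOS, CO/H2, toluene, 60 °C) gives (4S,5S,6Z,8S,9R,10S,12R)-13-[3-bromo-5-(triisopropylsilyloxy)phenyl]-9-(tert-butyldimethylsilyloxy)-4,10-dimethoxy-6,8,12-trimethyl-5-(triethylsilyloxy)tridec-6-enal F6. Still–Gennari olefination with the phosphonate of step 11 gives ethyl (2Z,6S,7S,8Z,10S,11R,12S,14R)-15-[3-bromo-5-(triisopropylsilyloxy)phenyl]-11-(tert-butyldimethylsilyloxy)-6,12-dimethoxy-2,8,10,14-tetramethyl-7-(triethylsilyloxy)pentadeca-2,8-dienoate F7. Aminolysis with the aluminium amide made from Me3Al and NH4Cl gives 31.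

Step 20 (macrocyclic copper-catalysed amidation). Risks are oligomerisation, Z to E isomerisation of the enamide at 100 °C, and loss of the aryl silyl ether. The fallback sets out from 22 (and uses acid 27) and comes back at 32 by macrolactamisation. Pd2(dba)3/BINAP-catalysed coupling of 22 with benzophenone imine (Cs2CO3, toluene, 90 °C) gives the N-(diphenylmethylene)aniline analogue of 22 F8. Transimination with NH2OH·HCl/NaOAc in MeOH gives the aniline analogue of 22 F9. Hydroboration with 9-BBN and Suzuki coupling with 27 under the conditions of step 19 give (2Z,6S,7S,8Z,10S,11R,12S,14R)-15-[3-amino-5-(triisopropylsilyloxy)phenyl]-11-(tert-butyldimethylsilyloxy)-6,12-dimethoxy-2,8,10,14-tetramethyl-7-(triethylsilyloxy)pentadeca-2,8-dienoic acid F10. High-dilution lactamisation with 2-chloro-1-methylpyridinium iodide and Et3N (CH2Cl2, 40 °C) gives 32.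

**Further compounds**
F1 | step 7 | (2S,4R)-5-[3-bromo-5-(triisopropylsilyloxy)phenyl]-4-methyl-2-(phenylaminooxy)pentan-1-ol | OC[C@@H](ONc1ccccc1)C[C@H](C)Cc1cc(Br)cc(O[Si](C(C)C)(C(C)C)C(C)C)c1
F2 | step 7 | (2S,4R)-5-[3-bromo-5-(triisopropylsilyloxy)phenyl]-4-methylpentane-1,2-diol | OC[C@@H](O)C[C@H](C)Cc1cc(Br)cc(O[Si](C(C)C)(C(C)C)C(C)C)c1
F3 | step 7 | (2S,4R)-5-[3-bromo-5-(triisopropylsilyloxy)phenyl]-1-(tert-butyldimethylsilyloxy)-4-methylpentan-2-ol | CC(C)(C)[Si](C)(C)OC[C@@H](O)C[C@H](C)Cc1cc(Br)cc(O[Si](C(C)C)(C(C)C)C(C)C)c1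
F4 | step 7 | tert-butyl{[(2S,4R)-5-[3-bromo-5-(triisopropylsilyloxy)phenyl]-2-methoxy-4-methylpentyl]oxy}dimethylsilane | CC(C)(C)[Si](C)(C)OC[C@@H](OC)C[C@H](C)Cc1cc(Br)cc(O[Si](C(C)C)(C(C)C)C(C)C)c1
F5 | step 7 | (2S,4R)-5-[3-bromo-5-(triisopropylsilyloxy)phenyl]-2-methoxy-4-methylpentan-1-ol | OC[C@@H](OC)C[C@H](C)Cc1cc(Br)cc(O[Si](C(C)C)(C(C)C)C(C)C)c1
F6 | step 19 | (4S,5S,6Z,8S,9R,10S,12R)-13-[3-bromo-5-(triisopropylsilyloxy)phenyl]-9-(tert-butyldimethylsilyloxy)-4,10-dimethoxy-6,8,12-trimethyl-5-(triethylsilyloxy)tridec-6-enal | O=CCC[C@H](OC)[C@@H](O[Si](CC)(CC)CC)/C(C)=C\[C@H](C)[C@@H](O[Si](C)(C)C(C)(C)C)[C@@H](OC)C[C@H](C)Cc1cc(Br)cc(O[Si](C(C)C)(C(C)C)C(C)C)c1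
F7 | step 19 | ethyl (2Z,6S,7S,8Z,10S,11R,12S,14R)-15-[3-bromo-5-(triisopropylsilyloxy)phenyl]-11-(tert-butyldimethylsilyloxy)-6,12-dimethoxy-2,8,10,14-tetramethyl-7-(triethylsilyloxy)pentadeca-2,8-dienoate | CCOC(=O)/C(C)=C\CC[C@H](OC)[C@@H](O[Si](CC)(CC)CC)/C(C)=C\[C@H](C)[C@@H](O[Si](C)(C)C(C)(C)C)[C@@H](OC)C[C@H](C)Cc1cc(Br)cc(O[Si](C(C)C)(C(C)C)C(C)C)c1
F8 | step 20 | N-(diphenylmethylene)aniline analogue of 22 (N=CPh2 in place of Br) | C=C[C@H](OC)[C@@H](O[Si](CC)(CC)CC)/C(C)=C\[C@H](C)[C@@H](O[Si](C)(C)C(C)(C)C)[C@@H](OC)C[C@H](C)Cc1cc(N=C(c2ccccc2)c2ccccc2)cc(O[Si](C(C)C)(C(C)C)C(C)C)c1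
F9 | step 20 | aniline analogue of 22 (NH2 in place of Br) | C=C[C@H](OC)[C@@H](O[Si](CC)(CC)CC)/C(C)=C\[C@H](C)[C@@H](O[Si](C)(C)C(C)(C)C)[C@@H](OC)C[C@H](C)Cc1cc(N)cc(O[Si](C(C)C)(C(C)C)C(C)C)c1
F10 | step 20 | (2Z,6S,7S,8Z,10S,11R,12S,14R)-15-[3-amino-5-(triisopropylsilyloxy)phenyl]-11-(tert-butyldimethylsilyloxy)-6,12-dimethoxy-2,8,10,14-tetramethyl-7-(triethylsilyloxy)pentadeca-2,8-dienoic acid | OC(=O)/C(C)=C\CC[C@H](OC)[C@@H](O[Si](CC)(CC)CC)/C(C)=C\[C@H](C)[C@@H](O[Si](C)(C)C(C)(C)C)[C@@H](OC)C[C@H](C)Cc1cc(N)cc(O[Si](C(C)C)(C(C)C)C(C)C)c1
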